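**Retrosynthetic overview**

1. The 2-arylbenzofuran is cut at C2–C1′ (furan ring B to resorcinol ring C), at O1–C2 and at C3–C3a. This leaves three pieces: a 2-geranyl-4-iodoresorcinol (ring A with the side chain), ethynyltrimethylsilane (C3 and C2) and 5-iodoresorcinol (ring C).
2. Enabling feature: C2=C3 of ring B (C3 bears only H, C2 bears O1 and C1′) is at the oxidation level of an alkyne, and O1 is a phenol oxygen on C7a, ortho to C3a. Ring B is therefore the cycloisomer of an ortho-hydroxy diarylacetylene. C1′ is meta to both hydroxyls of ring C, so it is electronically unbiased and available as an aryl iodide.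
3. Ring A: C7 lies between O1 and the C6 oxygen, so it is C2 of resorcinol, the position a directed ortho-metalation of the bis-MOM ether reaches first. A second metalation at the neighbouring position places iodine at the future C3a.
4. Order of rings: rings A and C are bought as benzenes. Ring B is the only ring made; it is closed last (O1–C2, 5-endo-dig) in the key step, directly after the C2–C1′ bond forms in the same flask, and the step releases the unprotected natural product.

Key step: step 5

Remark (assumption): geranyl bromide, ethynyltrimethylsilane and 5-iodobenzene-1,3-diol are taken as purchasable. The target has no stereocentre; its only stereo-element, the (E)-C2′=C3′ double bond, is brought in with geranyl bromide and is not touched afterwards. "Geranyl" below means (2E)-3,7-dimethylocta-2,6-dien-1-yl.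

**Route**

Step 1
Reactants: 1 resorcinol (benzene-1,3-diol)
Product: 2 1,3-bis(methoxymethoxy)benzene
Conditions: NaH, MOMCl, DMF, 0 °C → rt
Reagents that add atoms: chloromethyl methyl ether (MOMCl), COCCl
Why: Williamson-type O-alkylation of the bis-phenoxide with the reactive α-chloro ether (MOM protection) should install the two acetal groups that direct both later metalations.

Step 2
Reactants: 2 1,3-bis(methoxymethoxy)benzene; 3 geranyl bromide
Product: 5 2-geranyl-1,3-bis(methoxymethoxy)benzene, via 2-lithio-1,3-bis(methoxymethoxy)benzene 4 (not isolated)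
Conditions: n-BuLi, THF, 0 °C → rt; then CuBr·SMe2 (10 mol %), 3, −78 °C → rt
Reagents that add atoms: none
Why: Directed ortho-metalation should occur at C2, flanked by both acetal oxygens, and copper-catalysed SN2 allylic substitution on the primary bromide should attach the chain at C1′ without allylic transposition, so the (E) geometry is carried over.

Step 3
Reactants: 5 2-geranyl-1,3-bis(methoxymethoxy)benzene
Product: 7 2-geranyl-4-iodo-1,3-bis(methoxymethoxy)benzene, via [3-geranyl-2,4-bis(methoxymethoxy)phenyl]lithium 6 (not isolated)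
Conditions: n-BuLi, TMEDA, THF, −20 → 0 °C; then ICH2CH2I, −78 °C → rt
Reagents that add atoms: 1,2-diiodoethane, ICCI
Why: A second directed ortho-metalation should occur at C4 (equivalent to C6 by symmetry), where acetal-directed kinetic deprotonation is expected to outrun removal of a benzylic–allylic proton, and iodine transfer from 1,2-diiodoethane (with loss of ethene) leaves the olefins untouched.

Step 4
Reactants: 7 2-geranyl-4-iodo-1,3-bis(methoxymethoxy)benzene
Product: 8 2-geranyl-4-iodobenzene-1,3-diol
Conditions: TsOH·H2O (0.2 equiv), MeOH, rt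
Reagents that add atoms: none
Why: Acid-catalysed transacetalisation of the aryl MOM ethers to methanol should free both phenols, since the mixed acetal ionises under a mild sulfonic acid at room temperature faster than the trisubstituted olefins are protonated.

Step 5
Reactants: 8 2-geranyl-4-iodobenzene-1,3-diol; 9 ethynyltrimethylsilane; 10 5-iodobenzene-1,3-diol
Product: 14 mulberrofuran L [5-{7-geranyl-6-hydroxy-1-benzofuran-2-yl}benzene-1,3-diol], via silylalkyne 11 (not isolated), via ethynylphenol 12 (not isolated), via diarylacetylene 13 (not isolated)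
Conditions: PdCl2(PPh3)2 (5 mol %), CuI (5 mol %), Et3N, DMF, 9 (1.05 equiv), Ar, rt → 40 °C; argon purge/brief vacuum; then 10 (1.0 equiv), CsF (2 equiv), 40 °C; then 70 °C
Reagents that add atoms: none
Why: Zerovalent palladium, formed in the flask from PdCl2(PPh3)2, inserts into the C–I bond of 8 and takes up the copper acetylide of 9 (Sonogashira coupling) to give 11; after excess 9 is purged, fluoride slowly unmasks the terminal alkyne 12 in the presence of 10, whose arylpalladium iodide takes up the copper acetylide of 12 and by reductive elimination forms the sp-carbon–C1′ bond of 13, which is the C2–C1′ bond of the target. On warming, the phenoxide oxygen ortho to the alkyne adds across the copper- or palladium-activated triple bond and closes the furan ring at O1–C2 in a 5-endo-dig hydroalkoxylation (closure at the heteroatom), and protonation at C3 gives 14. The closest known reaction types are the one-pot Sonogashira/desilylation/Sonogashira synthesis of unsymmetrical diarylalkynes from two aryl iodides and a silylacetylene, and the domino coupling–cycloisomerisation of ortho-ethynylphenols or ortho-iodophenols with aryl halides or arylacetylenes to 2-arylbenzofurans (Castro–Stephens-type heteroannulation). No stereocentre is formed and the (E)-olefin is not touched by the catalysts. The step needs cross-coupling before ring closure, one aryl group per alkyne terminus and closure onto the right oxygen: the order of addition with removal of excess 9 keeps the two aryl iodides apart, slow fluoride release keeps the concentration of 12 low against homocoupling and premature cycloisomerisation (coupling at 40 °C, ring closure only at 70 °C), 10 is held at one equivalent so no arylpalladium remains to arylate C3, and only the hydroxyl on C3 of ring A is ortho to the alkyne, the C1 hydroxyl and the two meta hydroxyls of ring C being out of reach.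

**Compound list**

1 | resorcinol (benzene-1,3-diol) | Oc1cccc(O)c1 | starting material
2 | 1,3-bis(methoxymethoxy)benzene | COCOc1cccc(OCOC)c1 | intermediate
3 | geranyl bromide, (2E)-1-bromo-3,7-dimethylocta-2,6-diene | CC(C)=CCC/C(C)=C/CBr | starting material
4 | 2-lithio-1,3-bis(methoxymethoxy)benzene | [Li]c1c(OCOC)cccc1OCOC | intermediate
5 | 2-[(2E)-3,7-dimethylocta-2,6-dien-1-yl]-1,3-bis(methoxymethoxy)benzene | CC(C)=CCC/C(C)=C/Cc1c(OCOC)cccc1OCOC | intermediate
6 | {3-[(2E)-3,7-dimethylocta-2,6-dien-1-yl]-2,4-bis(methoxymethoxy)phenyl}lithium | CC(C)=CCC/C(C)=C/Cc1c(OCOC)ccc([Li])c1OCOC | intermediate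
7 | 2-[(2E)-3,7-dimethylocta-2,6-dien-1-yl]-4-iodo-1,3-bis(methoxymethoxy)benzene | CC(C)=CCC/C(C)=C/Cc1c(OCOC)ccc(I)c1OCOC | intermediate
8 | 2-[(2E)-3,7-dimethylocta-2,6-dien-1-yl]-4-iodobenzene-1,3-diol | CC(C)=CCC/C(C)=C/Cc1c(O)ccc(I)c1O | intermediate
9 | ethynyltrimethylsilane | C#C[Si](C)(C)C | starting material
10 | 5-iodobenzene-1,3-diol (5-iodoresorcinol) | Oc1cc(O)cc(I)c1 | starting material
11 | 2-[(2E)-3,7-dimethylocta-2,6-dien-1-yl]-4-[(trimethylsilyl)ethynyl]benzene-1,3-diol | CC(C)=CCC/C(C)=C/Cc1c(O)ccc(C#C[Si](C)(C)C)c1O | intermediate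
12 | 2-[(2E)-3,7-dimethylocta-2,6-dien-1-yl]-4-ethynylbenzene-1,3-diol | CC(C)=CCC/C(C)=C/Cc1c(O)ccc(C#C)c1O | intermediate
13 | 4-[(3,5-dihydroxyphenyl)ethynyl]-2-[(2E)-3,7-dimethylocta-2,6-dien-1-yl]benzene-1,3-diol | CC(C)=CCC/C(C)=C/Cc1c(O)ccc(C#Cc2cc(O)cc(O)c2)c1O | intermediate
14 | mulberrofuran L, 5-{7-[(2E)-3,7-dimethylocta-2,6-dien-1-yl]-6-hydroxy-1-benzofuran-2-yl}benzene-1,3-diol | CC(C)=CCC/C(C)=C/Cc1c(O)ccc2cc(-c3cc(O)cc(O)c3)oc12 | target

**Totals**

Total step count: 5. Longest linear sequence: 5 steps (1 → 2 → 5 → 7 → 8 → 14); 3, 9 and 10 are bought.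

**Steps most likely to fail, with fallbacks**

Step 5. What may go wrong: the freshly unmasked ortho-ethynylphenol may cycloisomerise to a 2-unsubstituted benzofuran before it is arylated, the alkyne may homocouple oxidatively, or the polyphenolates may oxidise in air. Fallback: the alkyne is moved to the resorcinol ring, where it cannot cyclise, and the sequence is run stepwise with isolation. It sets out from 10. Sonogashira coupling of 10 with 9 (PdCl2(PPh3)2, CuI, Et3N, THF, rt) should give 5-[(trimethylsilyl)ethynyl]benzene-1,3-diol F1. Methanolysis (K2CO3, MeOH, rt) should give 5-ethynylbenzene-1,3-diol F2, which is purified. Coupling of F2 with 8 (PdCl2(PPh3)2, CuI, Et3N, DMF, rt then 70 °C) is the classical ortho-iodophenol/arylacetylene heteroannulation and comes back to the route at 13, which should cyclise in the same flask to 14.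

Step 3. What may go wrong: the doubly activated benzylic–allylic C1′ methylene of 5 may be deprotonated in competition with ring lithiation, or metalation may be incomplete. Fallback: the order is inverted so that no geranyl group is present when the ring is functionalised, and the two-carbon unit is installed before the side chain. It sets out from 2.
- Electrophilic iodination (NIS, MeCN, rt) should give 1-iodo-2,4-bis(methoxymethoxy)benzene F3, para to one acetal oxygen and ortho to the other.
- Sonogashira coupling with ethynyltri(propan-2-yl)silane (PdCl2(PPh3)2, CuI, Et3N, 50 °C) should give {[2,4-bis(methoxymethoxy)phenyl]ethynyl}tri(propan-2-yl)silane F4.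
- n-BuLi (THF, 0 °C) should lithiate the position between the two acetal oxygens to give {2,6-bis(methoxymethoxy)-3-{[tri(propan-2-yl)silyl]ethynyl}phenyl}lithium F5 (not isolated). With CuBr·SMe2 (10 mol %) and 3 this should give {[3-geranyl-2,4-bis(methoxymethoxy)phenyl]ethynyl}tri(propan-2-yl)silane F6.
- TsOH·H2O in MeOH should then give 2-geranyl-4-{[tri(propan-2-yl)silyl]ethynyl}benzene-1,3-diol F7.
- F7 enters step 5 in place of 11: TBAF in the presence of 10, PdCl2(PPh3)2, CuI and Et3N in DMF should unmask 12 in the flask, where the fallback comes back to the route.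

Step 4. What may go wrong: a freed ortho-hydroxyl may add to the C2′=C3′ olefin under acid (chroman formation), the chain may undergo cation–olefin cyclisation, or the electron-rich aryl iodide may be protodeiodinated. Fallback: the acetal protecting group is changed to one cleaved by fluoride, so that the geranyl phenol never meets a Brønsted acid. It sets out from 1.
- NaH and 2-(trimethylsilyl)ethoxymethyl chloride in DMF should give 1,3-bis{[2-(trimethylsilyl)ethoxy]methoxy}benzene F8.
- n-BuLi (THF, 0 °C → rt) should give the 2-lithio derivative, (2,6-bis{[2-(trimethylsilyl)ethoxy]methoxy}phenyl)lithium F9 (not isolated). With CuBr·SMe2 (10 mol %) and 3 this should give 2-geranyl-1,3-bis{[2-(trimethylsilyl)ethoxy]methoxy}benzene F10.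
- n-BuLi/TMEDA should give (3-geranyl-2,4-bis{[2-(trimethylsilyl)ethoxy]methoxy}phenyl)lithium F11 (not isolated). With 1,2-diiodoethane this should give 2-geranyl-4-iodo-1,3-bis{[2-(trimethylsilyl)ethoxy]methoxy}benzene F12.
- TBAF (DMPU, THF, 60 °C) should then fragment both acetals and come back to the route at 8.

**Further compounds**

F1 | step 5 | 5-[(trimethylsilyl)ethynyl]benzene-1,3-diol | C[Si](C)(C)C#Cc1cc(O)cc(O)c1
F2 | step 5 | 5-ethynylbenzene-1,3-diol | C#Cc1cc(O)cc(O)c1
F3 | step 3 | 1-iodo-2,4-bis(methoxymethoxy)benzene | COCOc1ccc(I)c(OCOC)c1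
F4 | step 3 | {[2,4-bis(methoxymethoxy)phenyl]ethynyl}tri(propan-2-yl)silane | COCOc1ccc(C#C[Si](C(C)C)(C(C)C)C(C)C)c(OCOC)c1
F5 | step 3 | {2,6-bis(methoxymethoxy)-3-{[tri(propan-2-yl)silyl]ethynyl}phenyl}lithium | COCOc1ccc(C#C[Si](C(C)C)(C(C)C)C(C)C)c(OCOC)c1[Li]
F6 | step 3 | {[3-[(2E)-3,7-dimethylocta-2,6-dien-1-yl]-2,4-bis(methoxymethoxy)phenyl]ethynyl}tri(propan-2-yl)silane | CC(C)=CCC/C(C)=C/Cc1c(OCOC)ccc(C#C[Si](C(C)C)(C(C)C)C(C)C)c1OCOC
F7 | step 3 | 2-[(2E)-3,7-dimethylocta-2,6-dien-1-yl]-4-{[tri(propan-2-yl)silyl]ethynyl}benzene-1,3-diol | CC(C)=CCC/C(C)=C/Cc1c(O)ccc(C#C[Si](C(C)C)(C(C)C)C(C)C)c1O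
F8 | step 4 | 1,3-bis{[2-(trimethylsilyl)ethoxy]methoxy}benzene | C[Si](C)(C)CCOCOc1cccc(OCOCC[Si](C)(C)C)c1
F9 | step 4 | (2,6-bis{[2-(trimethylsilyl)ethoxy]methoxy}phenyl)lithium | [Li]c1c(OCOCC[Si](C)(C)C)cccc1OCOCC[Si](C)(C)C
F10 | step 4 | 2-[(2E)-3,7-dimethylocta-2,6-dien-1-yl]-1,3-bis{[2-(trimethylsilyl)ethoxy]methoxy}benzene | CC(C)=CCC/C(C)=C/Cc1c(OCOCC[Si](C)(C)C)cccc1OCOCC[Si](C)(C)C
F11 | step 4 | (3-[(2E)-3,7-dimethylocta-2,6-dien-1-yl]-2,4-bis{[2-(trimethylsilyl)ethoxy]methoxy}phenyl)lithium | CC(C)=CCC/C(C)=C/Cc1c(OCOCC[Si](C)(C)C)ccc([Li])c1OCOCC[Si](C)(C)C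
F12 | step 4 | 2-[(2E)-3,7-dimethylocta-2,6-dien-1-yl]-4-iodo-1,3-bis{[2-(trimethylsilyl)ethoxy]methoxy}benzene | CC(C)=CCC/C(C)=C/Cc1c(OCOCC[Si](C)(C)C)ccc(I)c1OCOCC[Si](C)(C)C
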